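**Strategy.** The dimethylpyranone ring fused to the B ring is cut back to an aryl 1,1-dimethylpropargyl ether on a finished (2S)-flavanone. Heating that ether triggers a propargyl Claisen shift, tautomerisation, hydrogen shift and oxa-6π ring closure, which builds the C4a'–C4' bond and the pyran ring in one operation. The step relies on O1' (on C8a') having only one open ortho carbon, C4a', because C8' already carries oxygen. The precursor is the tribenzyl-protected (2S)-flavanone whose B-ring oxygen para to C2 carries the 2-methylbut-3-yn-2-yl group; it is made through a chalcone and secured in (2S) form by a transfer-hydrogenation kinetic resolution. Markovnikov hydration, oxidation and hydrogenolysis then finish the target.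

Key step: step 5

**Remarks on the chemistry**
- Primed locants (O1', C2', C3', C4', C4a', C5'–C8', C8a') refer to the 2,2-dimethylchroman ring of the target; unprimed locants refer to the flavanone.
- The propargyl ether is installed at the aldehyde stage and every phenol is capped as a benzyl ether, so no phenoxide is ever generated on the chiral flavanone (a B-ring phenoxide para to C2 would open the pyranone and racemise C2).
- Assumption: acetophenone 4 is treated as a catalogue compound.
- Assumption: the sense of the kinetic resolution in step 4 is taken from the usual facial preference of TsDPEN transfer-hydrogenation catalysts with chroman-4-ones. Should the recovered ketone prove to be (2R), the (S,S)-catalyst would be used instead.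

**Route**

Step 1
Reactants: 1 3-(benzyloxy)-4-hydroxybenzaldehyde; 2 3-chloro-3-methylbut-1-yne
Product: 3 3-(benzyloxy)-4-[(2-methylbut-3-yn-2-yl)oxy]benzaldehyde
Conditions: K2CO3, KI (cat.), CuI (cat.), DMF, 60 °C
Reagents that add atoms: none
Why: Copper-assisted propargylic O-alkylation of the phenoxide (Williamson-type etherification via the copper acetylide of the tertiary chloride) is the standard entry to aryl 1,1-dimethylpropargyl ethers, and the aldehyde has no α-hydrogen to react with the carbonate base.

Step 2
Reactants: 3 3-(benzyloxy)-4-[(2-methylbut-3-yn-2-yl)oxy]benzaldehyde; 4 1-[2,4-bis(benzyloxy)-6-hydroxyphenyl]ethan-1-one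
Product: 5 (2E)-1-[2,4-bis(benzyloxy)-6-hydroxyphenyl]-3-{3-(benzyloxy)-4-[(2-methylbut-3-yn-2-yl)oxy]phenyl}prop-2-en-1-one
Conditions: KOH (aq.), EtOH, rt
Reagents that add atoms: none
Why: Claisen–Schmidt condensation of the methyl ketone with the non-enolisable aldehyde should give the E-enone under thermodynamic control, and the propargyl ether cannot isomerise in base because its propargylic carbon is quaternary.

Step 3
Reactants: 5 (2E)-1-[2,4-bis(benzyloxy)-6-hydroxyphenyl]-3-{3-(benzyloxy)-4-[(2-methylbut-3-yn-2-yl)oxy]phenyl}prop-2-en-1-one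
Product: 6 rac-5,7-bis(benzyloxy)-2-{3-(benzyloxy)-4-[(2-methylbut-3-yn-2-yl)oxy]phenyl}chroman-4-one
Conditions: NaOAc, EtOH, reflux
Reagents that add atoms: none
Why: Intramolecular 6-endo-trig oxa-Michael addition of the free ortho-phenol to the enone is expected to favour the flavanone because the flanking benzyloxy group twists the chalcone out of conjugation; C2 forms as the racemate at this point.

Step 4
Reactants: 6 rac-5,7-bis(benzyloxy)-2-{3-(benzyloxy)-4-[(2-methylbut-3-yn-2-yl)oxy]phenyl}chroman-4-one
Product: 7 (2S)-5,7-bis(benzyloxy)-2-{3-(benzyloxy)-4-[(2-methylbut-3-yn-2-yl)oxy]phenyl}chroman-4-one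
Conditions: [Cp*RhCl((R,R)-TsDPEN)] (1 mol %), HCO2H/Et3N (5:2), EtOAc, rt, stopped just past half conversion
Reagents that add atoms: none
Why: Noyori–Ikariya asymmetric transfer hydrogenation run as a kinetic resolution: with the (R,R)-catalyst the (2R)-ketone is the matched substrate and should be reduced to the 2,4-cis (2R,4R)-carbinol, so the (2S)-ketone remains and is isolated; the outer-sphere hydride transfer leaves the alkyne and benzyl ethers alone and the acidic formate medium does not open the pyranone, so C2 is fixed here by selection.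

Step 5
Reactants: 7 (2S)-5,7-bis(benzyloxy)-2-{3-(benzyloxy)-4-[(2-methylbut-3-yn-2-yl)oxy]phenyl}chroman-4-one
Product: 11 (2S)-5,7-bis(benzyloxy)-2-[8-(benzyloxy)-2,2-dimethyl-2H-chromen-6-yl]chroman-4-one, via allenyl dienone 8 (not isolated), via allenylphenol 9 (not isolated), via quinone methide 10 (not isolated)
Conditions: o-xylene (degassed), 140 °C, sealed tube
Reagents that add atoms: none
Why: On heating, 7 should undergo the aromatic propargyl Claisen rearrangement (a [3,3] shift that cleaves the O–CMe2 bond and joins the terminal alkyne carbon to the free ortho carbon) to allenyl dienone 8, which enolises to allenylphenol 9; a 1,5-hydrogen shift from the phenol oxygen to the central allene carbon gives ortho-quinone methide 10, and a thermally allowed disrotatory oxa-6π electrocyclisation re-forms the O–CMe2 bond as O1'–C2' and closes the six-membered pyran ring. The closest known reaction type is the thermal conversion of aryl 1,1-dimethylpropargyl ethers into 2,2-dimethyl-2H-chromenes. Relative to 7, only C4a'–C4' is a net new skeletal bond, since O1'–C2' is broken and made again within the cascade. No stereocentre is created; the ring carbon of 8 that carries the allene is sp3 only transiently. The required regioselectivity is secured by the substrate: a shift to the benzyloxy-bearing ortho carbon gives a dienone that cannot tautomerise and can only revert, and the para carbon is blocked by the flavanone. C2 must survive, which is why the medium is neutral, aprotic and amine-free and all phenols are capped, so that no base or phenoxide can start a retro-oxa-Michael opening of the pyranone.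

Step 6
Reactants: 11 (2S)-5,7-bis(benzyloxy)-2-[8-(benzyloxy)-2,2-dimethyl-2H-chromen-6-yl]chroman-4-one
Product: 12 (2S)-5,7-bis(benzyloxy)-2-[8-(benzyloxy)-4-hydroxy-2,2-dimethylchroman-6-yl]chroman-4-one (both C4' epimers)
Conditions: Co(acac)2 (cat.), PhSiH3, O2 (1 atm), THF/i-PrOH, rt
Reagents that add atoms: dioxygen, O=O
Why: Mukaiyama hydration: hydrogen-atom transfer from the cobalt hydride to C3' should give the benzylic C4' radical, which is trapped by dioxygen and reduced to the carbinol (Markovnikov), while the ketone and benzyl ethers are inert; the C4' configuration is irrelevant because it is oxidised next.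

Step 7
Reactants: 12 (2S)-5,7-bis(benzyloxy)-2-[8-(benzyloxy)-4-hydroxy-2,2-dimethylchroman-6-yl]chroman-4-one
Product: 13 (2S)-5,7-bis(benzyloxy)-2-[8-(benzyloxy)-2,2-dimethyl-4-oxochroman-6-yl]chroman-4-one
Conditions: Dess–Martin periodinane, pyridine, CH2Cl2, 0 °C to rt
Reagents that add atoms: none
Why: Dess–Martin oxidation of the secondary benzylic alcohol under buffered, near-neutral conditions should give the aryl ketone without dehydrating the carbinol or touching C2, and any 4'-ketone already formed in step 6 converges on the same product.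

Step 8
Reactants: 13 (2S)-5,7-bis(benzyloxy)-2-[8-(benzyloxy)-2,2-dimethyl-4-oxochroman-6-yl]chroman-4-one
Product: 14 (2S)-5,7-dihydroxy-2-(8-hydroxy-2,2-dimethyl-4-oxochroman-6-yl)chroman-4-one
Conditions: H2 (1 atm), 10% Pd/C, EtOAc/MeOH, rt
Reagents that add atoms: none
Why: Catalytic hydrogenolysis should cleave the three aryl benzyl ethers, while both carbonyls are oxygen-conjugated aryl ketones (vinylogous esters) that resist reduction at 1 atm and the neutral medium leaves C2 untouched.

**Compound list**

1 | 3-(benzyloxy)-4-hydroxybenzaldehyde | O=Cc1ccc(O)c(OCc2ccccc2)c1 | starting material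
2 | 3-chloro-3-methylbut-1-yne | C#CC(C)(C)Cl | starting material
3 | 3-(benzyloxy)-4-[(2-methylbut-3-yn-2-yl)oxy]benzaldehyde | C#CC(C)(C)Oc1ccc(C=O)cc1OCc1ccccc1 | intermediate
4 | 1-[2,4-bis(benzyloxy)-6-hydroxyphenyl]ethan-1-one | CC(=O)c1c(O)cc(OCc2ccccc2)cc1OCc1ccccc1 | starting material
5 | (2E)-1-[2,4-bis(benzyloxy)-6-hydroxyphenyl]-3-{3-(benzyloxy)-4-[(2-methylbut-3-yn-2-yl)oxy]phenyl}prop-2-en-1-one | C#CC(C)(C)Oc1ccc(/C=C/C(=O)c2c(O)cc(OCc3ccccc3)cc2OCc2ccccc2)cc1OCc1ccccc1 | intermediate
6 | rac-5,7-bis(benzyloxy)-2-{3-(benzyloxy)-4-[(2-methylbut-3-yn-2-yl)oxy]phenyl}chroman-4-one | C#CC(C)(C)Oc1ccc(cc1OCc1ccccc1)C1CC(=O)c2c(OCc3ccccc3)cc(OCc3ccccc3)cc2O1 | intermediate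
7 | (2S)-5,7-bis(benzyloxy)-2-{3-(benzyloxy)-4-[(2-methylbut-3-yn-2-yl)oxy]phenyl}chroman-4-one | C#CC(C)(C)Oc1ccc(cc1OCc1ccccc1)[C@@H]1CC(=O)c2c(OCc3ccccc3)cc(OCc3ccccc3)cc2O1 | intermediate
8 | (2S)-5,7-bis(benzyloxy)-2-[5-(benzyloxy)-3-(3-methylbuta-1,2-dien-1-yl)-4-oxocyclohexa-1,5-dien-1-yl]chroman-4-one (allenyl dienone) | CC(C)=C=CC1C=C([C@@H]2CC(=O)c3c(OCc4ccccc4)cc(OCc4ccccc4)cc3O2)C=C(OCc2ccccc2)C1=O | intermediate (not isolated)
9 | (2S)-5,7-bis(benzyloxy)-2-[3-(benzyloxy)-4-hydroxy-5-(3-methylbuta-1,2-dien-1-yl)phenyl]chroman-4-one (allenylphenol) | CC(C)=C=Cc1cc([C@@H]2CC(=O)c3c(OCc4ccccc4)cc(OCc4ccccc4)cc3O2)cc(OCc2ccccc2)c1O | intermediate (not isolated)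
10 | (2S)-5,7-bis(benzyloxy)-2-[5-(benzyloxy)-3-(3-methylbut-2-en-1-ylidene)-4-oxocyclohexa-1,5-dien-1-yl]chroman-4-one (ortho-quinone methide) | CC(C)=CC=C1C=C([C@@H]2CC(=O)c3c(OCc4ccccc4)cc(OCc4ccccc4)cc3O2)C=C(OCc2ccccc2)C1=O | intermediate (not isolated)
11 | (2S)-5,7-bis(benzyloxy)-2-[8-(benzyloxy)-2,2-dimethyl-2H-chromen-6-yl]chroman-4-one | CC1(C)C=Cc2cc([C@@H]3CC(=O)c4c(OCc5ccccc5)cc(OCc5ccccc5)cc4O3)cc(OCc3ccccc3)c2O1 | intermediate
12 | (2S)-5,7-bis(benzyloxy)-2-[8-(benzyloxy)-4-hydroxy-2,2-dimethylchroman-6-yl]chroman-4-one (C4' epimer mixture) | CC1(C)CC(O)c2cc([C@@H]3CC(=O)c4c(OCc5ccccc5)cc(OCc5ccccc5)cc4O3)cc(OCc3ccccc3)c2O1 | intermediate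
13 | (2S)-5,7-bis(benzyloxy)-2-[8-(benzyloxy)-2,2-dimethyl-4-oxochroman-6-yl]chroman-4-one | CC1(C)CC(=O)c2cc([C@@H]3CC(=O)c4c(OCc5ccccc5)cc(OCc5ccccc5)cc4O3)cc(OCc3ccccc3)c2O1 | intermediate
14 | (2S)-5,7-dihydroxy-2-(8-hydroxy-2,2-dimethyl-4-oxochroman-6-yl)chroman-4-one | CC1(C)CC(=O)c2cc([C@@H]3CC(=O)c4c(O)cc(O)cc4O3)cc(O)c2O1 | target

**Step count**

Total steps: 8. Longest linear sequence: 8 steps (from 1 to 14).

**Steps most likely to fail**

Step 5. The risk is erosion of configuration at C2 during prolonged heating (enolisation followed by reversible opening of the pyranone), or a cascade that stalls before ring closure. The fallback decouples the thermal step from the stereocentre. It sets out from racemic flavanone 6, which is heated under the step 5 conditions to give rac-5,7-bis(benzyloxy)-2-[8-(benzyloxy)-2,2-dimethyl-2H-chromen-6-yl]chroman-4-one F1. The transfer-hydrogenation kinetic resolution of step 4 ((R,R)-catalyst, HCO2H/Et3N, EtOAc, rt) is then applied to F1, which no longer contains an alkyne. The unreacted ketone is compound 11, where the route is rejoined.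

Step 4. The risk is catalyst deactivation by the terminal alkyne (acetylide formation at the amido complex) or too small a rate difference between the enantiomers because the peri benzyloxy group at C5 crowds the carbonyl, so that high enantiopurity is not reached at a useful conversion. The fallback replaces the chemical resolution by a physical one. It sets out from racemate 6, which is separated by preparative supercritical-fluid chromatography on an immobilised amylose tris(3,5-dimethylphenylcarbamate) phase; the (2S)-enantiomer is taken on as compound 7. This fallback makes no new compound (F0).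

Step 6. The risk is net hydrogenation of the alkene (reduction of the benzylic radical before oxygen trapping) or silane reduction of a carbonyl, which would lower the amount of C4'-oxygenated material. The fallback changes from radical to ionic Markovnikov functionalisation. It sets out from chromene 11, which is treated with NBS in aqueous THF at 0 °C; water opens the bromonium ion at benzylic C4' to give the trans-bromohydrin (2S)-5,7-bis(benzyloxy)-2-[8-(benzyloxy)-3-bromo-4-hydroxy-2,2-dimethylchroman-6-yl]chroman-4-one F2. The A ring is deactivated toward bromination by its carbonyl and carries no free phenol. Radical debromination of F2 with Bu3SnH and AIBN in toluene at 80 °C then gives carbinol 12, where the route is rejoined.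

**Further compounds**

F1 | step 5 | rac-5,7-bis(benzyloxy)-2-[8-(benzyloxy)-2,2-dimethyl-2H-chromen-6-yl]chroman-4-one | CC1(C)C=Cc2cc(C3CC(=O)c4c(OCc5ccccc5)cc(OCc5ccccc5)cc4O3)cc(OCc3ccccc3)c2O1
F0 | step 4 | none | none
F2 | step 6 | (2S)-5,7-bis(benzyloxy)-2-[8-(benzyloxy)-3-bromo-4-hydroxy-2,2-dimethylchroman-6-yl]chroman-4-one (3',4'-trans, both trans diastereomers) | CC1(C)C(Br)C(O)c2cc([C@@H]3CC(=O)c4c(OCc5ccccc5)cc(OCc5ccccc5)cc4O3)cc(OCc3ccccc3)c2O1
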